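**Retrosynthetic overview**

- Feature: in the butenolide (lactone numbering O1, C2 carbonyl, C3 methyl-bearing, C4 carboxyl-bearing, C5 stereocentre), C4 is a branch point carrying the carboxyl carbon, C3 and C5. This branch is latent in methyl furan-2-carboxylate once a carbene is added across its 4,5-bond: furan C3 → C5, furan C4 → C4, furan C5 → carboxyl carbon, carbene carbon → C3, carbene ester carbon → C2.
- Endocyclic C3=C4 ⇐ exocyclic C3=CH2 (isomerisation) ⇐ C3 methylenation of a trans 4-carboxy-γ-lactone; C5 chain ⇐ cross-metathesis and hydrogenation of a C5-allyl lactone with a C14 ketal alkene.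
- γ-Lactone ⇐ retro-aldol opening and lactonisation of a cyclopropanol; C5 ⇐ Felkin–Anh allylation of a cyclopropanecarbaldehyde; cyclopropane ⇐ asymmetric copper-carbene addition to the furoate.
- Ring order: the sacrificial cyclopropane, fused to the dihydrofuran, is closed first; the lactone ring forms in the step that breaks it.

Key step: step 1

Assumption (chemistry): the (S,S)-configured bis(oxazoline) is taken to give the (1S,5S,6S) adduct; if the sense of induction proves opposite, the (R,R)-ligand is used and nothing else changes.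

**Route**

Step 1
Reactants: 1 methyl furan-2-carboxylate; 2 ethyl diazoacetate
Product: 3 6-ethyl 3-methyl (1S,5S,6S)-2-oxabicyclo[3.1.0]hex-3-ene-3,6-dicarboxylate (ester on C6 exo)
Conditions: Cu(OTf)2 (cat.), 2,2'-(propane-2,2-diyl)bis[(4S)-4-isopropyl-4,5-dihydrooxazole] (cat.), PhNHNH2 (cat.), CH2Cl2, 0 °C, slow addition of 2; recrystallisation
Reagents that add atoms: none
Why: Phenylhydrazine reduces Cu(OTf)2 to the monovalent copper–bis(oxazoline) complex, which takes N2 out of 2 to give an electrophilic copper carbene that adds in a concerted, asynchronous (2+1) fashion to the 4,5-double bond of 1. The closest known reaction type is the copper–bis(oxazoline) asymmetric cyclopropanation of furan-2-carboxylic esters with diazoacetates, so this is known chemistry on this substrate class. The three-membered ring is closed by this (2+1) cycloaddition, which forms both bonds from the carbene carbon (to furan C4 and to furan C5) in one step and fuses the cyclopropane cis to the dihydrofuran. C1 and C5 are cis by the ring fusion, C6 is exo because the carbene ester turns away from the furan ring during the approach, and the absolute sense of all three is set by the twofold-symmetric ligand, which should differentiate the two faces of the furan bond. The step needs site selectivity for the 4,5- over the 2,3-bond, secured by the ring ester that deactivates and shields its own double bond, and mono-addition, secured because the remaining alkene of 3 is an electron-poor alkoxy-acrylate. Slow addition of 2 suppresses carbene dimerisation, and recrystallisation of 3 should raise its enantiomeric purity.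

Step 2
Reactants: 3 6-ethyl 3-methyl (1S,5S,6S)-2-oxabicyclo[3.1.0]hex-3-ene-3,6-dicarboxylate
Product: 5 ethyl (1S,2S,3S)-2-formyl-3-[(2-methoxy-2-oxoacetyl)oxy]cyclopropane-1-carboxylate, via secondary ozonide 4 (not isolated)
Conditions: O3, CH2Cl2, −78 °C; then Me2S, −78 °C to rt
Reagents that add atoms: ozone, O=[O+][O-]
Why: Criegee ozonolysis cleaves the only C=C of 3 and Me2S reduces ozonide 4, so the ring carbon becomes the formyl group and the former furan ester carbon stays on oxygen as a methyl oxalyl ester, while the three cyclopropane stereocentres are not touched.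

Step 3
Reactants: 5 ethyl (1S,2S,3S)-2-formyl-3-[(2-methoxy-2-oxoacetyl)oxy]cyclopropane-1-carboxylate; 6 allyltrimethylsilane
Product: 7 ethyl (1S,2R,3S)-2-[(1S)-1-hydroxybut-3-en-1-yl]-3-[(2-methoxy-2-oxoacetyl)oxy]cyclopropane-1-carboxylate
Conditions: BF3·OEt2, CH2Cl2, −78 °C; then aq NaHCO3
Reagents that add atoms: none
Why: Hosomi–Sakurai allylation through an open transition state under Felkin–Anh control: the BF3-bound aldehyde should react in its bisected s-cis-like conformation with attack anti to the ring bond leading to the oxalate-bearing carbon (the most electron-withdrawing α-substituent, whose cis oxalate also shields the other face), which sets the carbinol centre as (S); oxalate and ethyl ester tolerate the Lewis acid at −78 °C.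

Step 4
Reactants: 7 ethyl (1S,2R,3S)-2-[(1S)-1-hydroxybut-3-en-1-yl]-3-[(2-methoxy-2-oxoacetyl)oxy]cyclopropane-1-carboxylate
Product: 10 (2S,3R)-2-allyl-5-oxotetrahydrofuran-3-carbaldehyde, via cyclopropanol 8 (not isolated), via open-chain hydroxy aldehyde 9 (not isolated)
Conditions: Ba(OH)2·8H2O, MeOH, 0 °C
Reagents that add atoms: none
Why: The doubly activated oxalate ester is cleaved first, the freed cyclopropanolate opens the donor–acceptor cyclopropane by retro-aldol scission of the bond to the ester-bearing carbon, and the secondary hydroxyl then closes the γ-lactone on the ethyl ester (5-exo-trig acyl substitution); the carbinol centre becomes C5 unchanged and the formyl-bearing centre keeps its cyclopropane configuration, which is also the more stable trans arrangement.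

Step 5
Reactants: 11 ethyl acetoacetate; 12 11-bromo-1-undecene
Product: 13 ethyl 2-acetyltridec-12-enoate (racemic)
Conditions: NaOEt, NaI (cat.), EtOH, reflux; 11 in excess
Reagents that add atoms: none
Why: Acetoacetic ester alkylation, an SN2 reaction of the stabilised sodium enolate with the primary bromide, with excess 11 limiting dialkylation.

Step 6
Reactants: 13 ethyl 2-acetyltridec-12-enoate
Product: 15 tetradec-13-en-2-one, via 2-acetyltridec-12-enoic acid 14 (not isolated)
Conditions: NaOH, H2O/EtOH, rt; then aq HCl, 60 °C
Reagents that add atoms: sodium hydroxide, [Na+].[OH-] (its oxygen is held by 14 only)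
Why: Saponification followed by decarboxylation of the β-keto acid through a six-membered transition state (acetoacetic ester ketone synthesis); the terminal alkene is inert.

Step 7
Reactants: 15 tetradec-13-en-2-one
Product: 16 2-(dodec-11-en-1-yl)-2-methyl-1,3-dioxolane
Conditions: HOCH2CH2OH, TsOH·H2O (cat.), toluene, reflux, Dean–Stark
Reagents that add atoms: ethylene glycol, OCCO
Why: Acid-catalysed ketalisation driven by azeotropic removal of water; the isolated terminal alkene should not migrate under catalytic sulfonic acid.

Step 8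
Reactants: 10 (2S,3R)-2-allyl-5-oxotetrahydrofuran-3-carbaldehyde; 16 2-(dodec-11-en-1-yl)-2-methyl-1,3-dioxolane
Product: 17 (2S,3R)-2-[13-(2-methyl-1,3-dioxolan-2-yl)tridec-2-en-1-yl]-5-oxotetrahydrofuran-3-carbaldehyde (E/Z mixture)
Conditions: RuCl2(=CHPh)(PCy3)(H2IMes) (second-generation Grubbs catalyst, cat.), 16 in excess, CH2Cl2, 40 °C
Reagents that add atoms: none
Why: Olefin cross-metathesis of two unhindered terminal alkenes, driven by loss of ethylene and by the excess of 16 (whose homodimer remains a competent partner); aldehyde, lactone and ketal are tolerated by the ruthenium carbene, and both alkene isomers converge in step 9.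

Step 9
Reactants: 17 (2S,3R)-2-[13-(2-methyl-1,3-dioxolan-2-yl)tridec-2-en-1-yl]-5-oxotetrahydrofuran-3-carbaldehyde
Product: 18 (2S,3R)-2-[13-(2-methyl-1,3-dioxolan-2-yl)tridecyl]-5-oxotetrahydrofuran-3-carbaldehyde
Conditions: H2 (1 atm), 10% Pd/C, EtOAc, rt
Reagents that add atoms: none
Why: Heterogeneous hydrogenation of the disubstituted alkene; in neutral, non-alcoholic solvent at 1 atm the aldehyde, lactone and ketal should not be reduced and no stereocentre is touched.

Step 10
Reactants: 18 (2S,3R)-2-[13-(2-methyl-1,3-dioxolan-2-yl)tridecyl]-5-oxotetrahydrofuran-3-carbaldehyde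
Product: 19 (2S,3R)-2-[13-(2-methyl-1,3-dioxolan-2-yl)tridecyl]-5-oxotetrahydrofuran-3-carboxylic acid
Conditions: NaClO2, NaH2PO4, 2-methyl-2-butene, t-BuOH/H2O, 0 °C to rt
Reagents that add atoms: sodium chlorite, [Na+].[O-]Cl=O
Why: Pinnick oxidation of the aldehyde through its chlorite adduct with 2-methyl-2-butene scavenging HOCl; the phosphate-buffered medium should spare the dioxolane, and the trans arrangement at the ring is the stable one.

Step 11
Reactants: 19 (2S,3R)-2-[13-(2-methyl-1,3-dioxolan-2-yl)tridecyl]-5-oxotetrahydrofuran-3-carboxylic acid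
Product: 22 (2S,3R)-4-methylene-5-oxo-2-(14-oxopentadecyl)tetrahydrofuran-3-carboxylic acid, via malonic diacid 20 (not isolated), via methylene ketal acid 21 (not isolated)
Conditions: MeOMgOCO2Me (2 M in DMF, excess), 130 °C; ice-cold dilute HCl, rapid extraction; 37% aq HCHO, PhNHMe, NaOAc, AcOH, rt; then 1 M HCl, THF, rt
Reagents that add atoms: formaldehyde, C=O; water, O (ketone oxygen on ketal hydrolysis); methyl magnesium carbonate, [Mg+2].[O-]C.COC([O-])=O (its CO2 unit is held by 20 only)
Why: Stiles carboxylation puts a carboxyl on the lactone α-carbon as a magnesium chelate, the resulting malonic half-acid undergoes decarboxylative Mannich methylenation with formaldehyde and N-methylaniline (the established α-methylenation of paraconic acids), and aqueous acid then hydrolyses the dioxolane, which had kept the methyl ketone out of the carboxylation; the chain-bearing centre is not enolisable and stays (S).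

Step 12
Reactants: 22 (2S,3R)-4-methylene-5-oxo-2-(14-oxopentadecyl)tetrahydrofuran-3-carboxylic acid
Product: 25 (2S)-4-methyl-5-oxo-2-(14-oxopentadecyl)-2,5-dihydrofuran-3-carboxylic acid, via exo mixed anhydride 23 (not isolated), via endo mixed anhydride 24 (not isolated)
Conditions: Ac2O, 100 °C; then THF/H2O, rt
Reagents that add atoms: acetic anhydride, CC(=O)OC(C)=O (its acetyl group is held by 23 and 24 only); water, O (hydrolysis of 24)
Why: Anhydride-induced exo-to-endo isomerisation of an α-methylene paraconic acid (the protolichesterinic-to-lichesterinic type): the mixed anhydride acidifies the ring C–H between the carboxyl and the exocyclic alkene, and enolisation with reprotonation at the methylene carbon moves the double bond into the ring, where it is tetrasubstituted and conjugated with both carbonyls; the C–H at the chain-bearing carbon is not involved, so (S) should be kept, and aqueous THF hydrolyses the mixed anhydride.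

**Compound list**

1 | methyl furan-2-carboxylate | COC(=O)c1ccco1 | starting material
2 | ethyl diazoacetate | CCOC(=O)C=[N+]=[N-] | starting material
3 | 6-ethyl 3-methyl (1S,5S,6S)-2-oxabicyclo[3.1.0]hex-3-ene-3,6-dicarboxylate | COC(=O)C1=C[C@H]2[C@H](C(=O)OCC)[C@H]2O1 | intermediate
4 | secondary ozonide (1,2,4-trioxolane) of 3 across its C3=C4 bond | COC(=O)C12OOC(O1)[C@H]1[C@H](C(=O)OCC)[C@H]1O2 | intermediate (not isolated)
5 | ethyl (1S,2S,3S)-2-formyl-3-[(2-methoxy-2-oxoacetyl)oxy]cyclopropane-1-carboxylate | O=C[C@H]1[C@H](C(=O)OCC)[C@H]1OC(=O)C(=O)OC | intermediate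
6 | allyltrimethylsilane | C=CC[Si](C)(C)C | starting material
7 | ethyl (1S,2R,3S)-2-[(1S)-1-hydroxybut-3-en-1-yl]-3-[(2-methoxy-2-oxoacetyl)oxy]cyclopropane-1-carboxylate | C=CC[C@H](O)[C@H]1[C@H](C(=O)OCC)[C@H]1OC(=O)C(=O)OC | intermediate
8 | ethyl (1S,2R,3S)-3-hydroxy-2-[(1S)-1-hydroxybut-3-en-1-yl]cyclopropane-1-carboxylate | C=CC[C@H](O)[C@H]1[C@H](C(=O)OCC)[C@H]1O | intermediate (not isolated)
9 | ethyl (3R,4S)-3-formyl-4-hydroxyhept-6-enoate | C=CC[C@H](O)[C@H](C=O)CC(=O)OCC | intermediate (not isolated)
10 | (2S,3R)-2-allyl-5-oxotetrahydrofuran-3-carbaldehyde | C=CC[C@@H]1OC(=O)C[C@H]1C=O | intermediate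
11 | ethyl acetoacetate | CCOC(=O)CC(C)=O | starting material
12 | 11-bromo-1-undecene | C=CCCCCCCCCCBr | starting material
13 | ethyl 2-acetyltridec-12-enoate (racemic) | CCOC(=O)C(C(C)=O)CCCCCCCCCC=C | intermediate
14 | 2-acetyltridec-12-enoic acid | OC(=O)C(C(C)=O)CCCCCCCCCC=C | intermediate (not isolated)
15 | tetradec-13-en-2-one | CC(=O)CCCCCCCCCCC=C | intermediate
16 | 2-(dodec-11-en-1-yl)-2-methyl-1,3-dioxolane | CC1(OCCO1)CCCCCCCCCCC=C | intermediate
17 | (2S,3R)-2-[13-(2-methyl-1,3-dioxolan-2-yl)tridec-2-en-1-yl]-5-oxotetrahydrofuran-3-carbaldehyde (E/Z mixture, E isomer drawn) | CC1(OCCO1)CCCCCCCCCC/C=C/C[C@@H]2OC(=O)C[C@H]2C=O | intermediate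
18 | (2S,3R)-2-[13-(2-methyl-1,3-dioxolan-2-yl)tridecyl]-5-oxotetrahydrofuran-3-carbaldehyde | CC1(OCCO1)CCCCCCCCCCCCC[C@@H]2OC(=O)C[C@H]2C=O | intermediate
19 | (2S,3R)-2-[13-(2-methyl-1,3-dioxolan-2-yl)tridecyl]-5-oxotetrahydrofuran-3-carboxylic acid | CC1(OCCO1)CCCCCCCCCCCCC[C@@H]2OC(=O)C[C@H]2C(=O)O | intermediate
20 | (2S,3R)-2-[13-(2-methyl-1,3-dioxolan-2-yl)tridecyl]-5-oxotetrahydrofuran-3,4-dicarboxylic acid (magnesium chelate in the flask, drawn as the free diacid; new centre undefined) | CC1(OCCO1)CCCCCCCCCCCCC[C@@H]2OC(=O)C(C(=O)O)[C@H]2C(=O)O | intermediate (not isolated)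
21 | (2S,3R)-4-methylene-2-[13-(2-methyl-1,3-dioxolan-2-yl)tridecyl]-5-oxotetrahydrofuran-3-carboxylic acid | CC1(OCCO1)CCCCCCCCCCCCC[C@@H]2OC(=O)C(=C)[C@H]2C(=O)O | intermediate (not isolated)
22 | (2S,3R)-4-methylene-5-oxo-2-(14-oxopentadecyl)tetrahydrofuran-3-carboxylic acid | CC(=O)CCCCCCCCCCCCC[C@@H]1OC(=O)C(=C)[C@H]1C(=O)O | intermediate
23 | acetic (2S,3R)-4-methylene-5-oxo-2-(14-oxopentadecyl)tetrahydrofuran-3-carboxylic anhydride | CC(=O)CCCCCCCCCCCCC[C@@H]1OC(=O)C(=C)[C@H]1C(=O)OC(C)=O | intermediate (not isolated)
24 | acetic (2S)-4-methyl-5-oxo-2-(14-oxopentadecyl)-2,5-dihydrofuran-3-carboxylic anhydride | CC(=O)CCCCCCCCCCCCC[C@@H]1OC(=O)C(C)=C1C(=O)OC(C)=O | intermediate (not isolated)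
25 | (2S)-4-methyl-5-oxo-2-(14-oxopentadecyl)-2,5-dihydrofuran-3-carboxylic acid | CC(=O)CCCCCCCCCCCCC[C@@H]1OC(=O)C(C)=C1C(=O)O | target

**Step count and risks**

Total steps: 12. Longest linear sequence: 9 steps (steps 1–4 and 8–12); steps 5–7 build the side-chain alkene and converge at step 8.

Most likely to fail, in order:

1. Step 12. The double bond may migrate incompletely, or the chain-bearing centre may lose configuration through enolisation of the butenolide toward a 2-acyloxyfuran in hot anhydride. The fallback avoids the exocyclic alkene altogether and sets out from 19. Double deprotonation (NaHMDS, THF, −78 °C) and MeI should give the trans 4-methyl acid (2S,3R,4R)-4-methyl-2-[13-(2-methyl-1,3-dioxolan-2-yl)tridecyl]-5-oxotetrahydrofuran-3-carboxylic acid F1, the known dianion methylation of paraconic acids. A second double deprotonation (LDA, THF, −78 °C) and PhSeBr should give the α-selenide F2, with selenium entering anti to the neighbouring carboxylate and therefore syn to the ring hydrogen. H2O2 (CH2Cl2, 0 °C) gives the selenoxide F3, whose syn elimination toward that ring hydrogen should give the conjugated butenolide ketal acid F4. Treatment with 1 M HCl in THF then removes the dioxolane and the sequence comes back to the route at 25.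

2. Step 11. Carboxylation at 130 °C may be incomplete or cause decomposition, and early loss of the ketal in the acid wash would expose the methyl ketone to the Mannich stage. The fallback sets out from 19 and uses low-temperature enolate chemistry. Double deprotonation (LiHMDS, THF, −78 °C) and Eschenmoser's salt (CH2=NMe2 iodide) should give the Mannich base (2S,3R,4S)-4-[(dimethylamino)methyl]-2-[13-(2-methyl-1,3-dioxolan-2-yl)tridecyl]-5-oxotetrahydrofuran-3-carboxylic acid F5. MeI in MeOH gives the trimethylammonium iodide F6, and aqueous NaHCO3 effects the elimination to the exocyclic methylene. The sequence comes back to the route at 21, which the closing acid treatment of step 11 (1 M HCl, THF) converts to 22.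

3. Step 1. Enantioselectivity may be insufficient, or carbene dimerisation may outrun addition to the electron-poor furan. The fallback replaces asymmetric catalysis by resolution and sets out from 1 and 2. Ligand-free copper catalysis (Cu(OTf)2, PhNHNH2, CH2Cl2, large excess of 1) should give the racemic exo adduct F7, that is 3 together with its (1R,5R,6R) mirror image. Preparative chromatography on a chiral stationary phase, followed by recrystallisation, separates the enantiomers and the sequence comes back to the route at 3.

**Further compounds**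

F1 | step 12 | (2S,3R,4R)-4-methyl-2-[13-(2-methyl-1,3-dioxolan-2-yl)tridecyl]-5-oxotetrahydrofuran-3-carboxylic acid | CC1(OCCO1)CCCCCCCCCCCCC[C@@H]2OC(=O)[C@H](C)[C@H]2C(=O)O
F2 | step 12 | (2S,3R,4R)-4-methyl-2-[13-(2-methyl-1,3-dioxolan-2-yl)tridecyl]-5-oxo-4-(phenylselanyl)tetrahydrofuran-3-carboxylic acid | CC1(OCCO1)CCCCCCCCCCCCC[C@@H]2OC(=O)[C@](C)([Se]c3ccccc3)[C@H]2C(=O)O
F3 | step 12 | selenoxide of F2 | CC1(OCCO1)CCCCCCCCCCCCC[C@@H]2OC(=O)[C@](C)([Se](=O)c3ccccc3)[C@H]2C(=O)O
F4 | step 12 | (2S)-4-methyl-2-[13-(2-methyl-1,3-dioxolan-2-yl)tridecyl]-5-oxo-2,5-dihydrofuran-3-carboxylic acid | CC1(OCCO1)CCCCCCCCCCCCC[C@@H]2OC(=O)C(C)=C2C(=O)O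
F5 | step 11 | (2S,3R,4S)-4-[(dimethylamino)methyl]-2-[13-(2-methyl-1,3-dioxolan-2-yl)tridecyl]-5-oxotetrahydrofuran-3-carboxylic acid | CC1(OCCO1)CCCCCCCCCCCCC[C@@H]2OC(=O)[C@H](CN(C)C)[C@H]2C(=O)O
F6 | step 11 | trimethylammonium iodide derived from F5 | CC1(OCCO1)CCCCCCCCCCCCC[C@@H]2OC(=O)[C@H](C[N+](C)(C)C)[C@H]2C(=O)O.[I-]
F7 | step 1 | racemic exo adduct (3 together with its mirror image; the (1R,5R,6R) enantiomer is drawn) | COC(=O)C1=C[C@@H]2[C@@H](C(=O)OCC)[C@@H]2O1
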